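The synthesis rests on disconnecting the C1–C10 bond shared by the six- and ten-membered carbocycles (briarane numbering). The six-membered ring (C1, C10–C14) is a cyclohexa-1,3-diene in disguise, since its C13=C14 alkene sits next to the cis C11,C12-diol and only the fusion atoms C1 and C10 are sp3; that bond is therefore the sigma bond of a 6π electrocyclisation. One thermal, transannular closure of a lactone-fused 14-membered trienone (C10=C11 E, C12=C13 Z, C2 carbonyl inward on C14=C1) forms both carbocycles, quaternary C1 and the C10 stereocentre together. The trienone comes from a Nozaki–Hiyama–Kishi coupling, a boron aldol, a macrocyclic Sonogashira coupling and a semihydrogenation.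

Key step: step 29

Remarks
- Atoms carry briarane locants throughout: C1–C14 ring carbons; C15, C16, C20 the methyls on C1, C5, C11; C17 (methyl C18) the lactone carbinol; C19 the lactone carbonyl.
- C17: osmylation of the open-chain E-enoate 4 on the face preferred by its allylic oxygen would lead to the arabino lactone (methyl C18 trans to C6, C17 epimeric to the target). The route therefore passes through butenolide 6, whose dihydroxylation gives the ribo lactone.
- Assumptions: in step 15 the fully substituted C8 is taken as the large ketone substituent. In step 25 the boron reagent from (−)-α-pinene is taken to direct the Z-enolate to the Re face of the aldehyde, as Z-enolates of ethyl ketones do. Should either sense be opposite, the enantiomeric reagent is used and nothing else changes.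

**Lactone fragment C4–C9**

Step 1
Reactants: 1 methyl (S)-2,2-dimethyl-1,3-dioxolane-4-carboxylate; 2 ethyl 2-(triphenylphosphoranylidene)propanoate
Product: 4 ethyl (E)-3-[(R)-2,2-dimethyl-1,3-dioxolan-4-yl]-2-methylprop-2-enoate, via glyceraldehyde acetonide 3 (not isolated)
Conditions: i-Bu2AlH, CH2Cl2, −78 °C; MeOH; then 2, −78 °C to rt; aq. potassium sodium tartrate
Reagents that add atoms: none
Why: Half-reduction of the ester and Wittig olefination in one flask avoid handling the volatile, configurationally labile aldehyde, bring in C6–C8 (C7 from the glycerate) and C17–C19, and should give mainly the E-enoate, whose geometry is not critical because step 2 converges both isomers.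

Step 2
Reactants: 4 ethyl (E)-3-[(R)-2,2-dimethyl-1,3-dioxolan-4-yl]-2-methylprop-2-enoate
Product: 6 (R)-5-(hydroxymethyl)-3-methylfuran-2(5H)-one, via dihydroxy enoate 5 (not isolated)
Conditions: CF3CO2H–H2O 9:1, 0 °C to rt, evaporate; then hν (254 nm, quartz), MeCN, p-toluenesulfonic acid (cat.), rt, dilute
Reagents that add atoms: none
Why: Acetonide hydrolysis followed by photochemical E/Z isomerisation of the enoate, in which the Z isomer is drained irreversibly by acid-catalysed lactonisation onto the C7 oxygen, should give the butenolide that allows C17 to be set correctly in step 4.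

Step 3
Reactants: 6 (R)-5-(hydroxymethyl)-3-methylfuran-2(5H)-one
Product: 7 (R)-3-methyl-5-[(triethylsilyloxy)methyl]furan-2(5H)-one
Conditions: Et3SiCl, imidazole, CH2Cl2, 0 °C
Reagents that add atoms: chlorotriethylsilane CC[Si](Cl)(CC)CC
Why: Standard silylation of the only hydroxyl, with a primary triethylsilyl ether chosen because it can be oxidised directly under Swern conditions in step 8.

Step 4
Reactants: 7 (R)-3-methyl-5-[(triethylsilyloxy)methyl]furan-2(5H)-one
Product: 8 2-C-methyl-5-O-triethylsilyl-L-ribono-1,4-lactone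
Conditions: OsO4 (5 mol %), N-methylmorpholine N-oxide, acetone–H2O 8:1, rt
Reagents that add atoms: N-methylmorpholine N-oxide C[N+]1([O-])CCOCC1; water O
Why: Catalytic osmium tetroxide syn-dihydroxylation of the butenolide should occur on the ring face opposite the C7 silyloxymethyl group, which sets C17 (hydroxyl trans to C6, methyl C18 cis) as in the target and gives a C8 carbinol whose configuration is erased in step 5.

Step 5
Reactants: 8 2-C-methyl-5-O-triethylsilyl-L-ribono-1,4-lactone
Product: 9 (3S,5S)-3-hydroxy-3-methyl-5-[(triethylsilyloxy)methyl]oxolane-2,4-dione (C8 keto lactone)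
Conditions: Dess–Martin periodinane, NaHCO3, CH2Cl2, 0 °C; cold non-aqueous filtration; used at once
Reagents that add atoms: none
Why: Dess–Martin oxidation converts the only secondary alcohol (C8) to the ketone under buffered, non-basic conditions that spare the tertiary C17 hydroxyl and the base-labile C7–H centre, provided the ketone is kept cold and used immediately.

Step 6
Reactants: 9 C8 keto lactone
Product: 10 (3S,4R,5S)-4-ethenyl-3,4-dihydroxy-3-methyl-5-[(triethylsilyloxy)methyl]oxolan-2-one (C8 vinyl carbinol)
Conditions: CH2=CHMgBr (3 equiv), CeCl3 (3 equiv), THF, −78 °C; AcOH, then aq. NH4Cl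
Reagents that add atoms: vinylmagnesium bromide C=C[Mg]Br
Why: 1,2-Addition of the weakly basic organocerium reagent (one equivalent is consumed by the C17 hydroxyl) should outrun enolisation toward C7 and should enter anti to both C6 and methyl C18, on the face of the C17 alkoxide, which sets C8 with its hydroxyl cis to C6 and brings in C9.

Step 7
Reactants: 10 C8 vinyl carbinol
Product: 11 8,17-bis-O-triethylsilyl ether of 10 (tris-silylated vinyl lactone)
Conditions: Et3SiOTf (3 equiv), 2,6-lutidine, CH2Cl2, 0 °C to rt
Reagents that add atoms: triethylsilyl trifluoromethanesulfonate CC[Si](CC)(CC)OS(=O)(=O)C(F)(F)F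
Why: The silyl triflate is reactive enough to cap both hindered tertiary alcohols (C8 and C17), a standard silylation that protects the lactone core for the chain extensions.

Step 8
Reactants: 11 tris-silylated vinyl lactone
Product: 12 C6 aldehyde (8,17-bis-O-triethylsilyl vinyl lactone carbaldehyde)
Conditions: (COCl)2, DMSO, CH2Cl2, −78 to −40 °C; Et3N, −78 to −20 °C; used crude and cold
Reagents that add atoms: none
Why: Under Swern conditions the primary triethylsilyl ether is cleaved and oxidised in one operation while the tertiary silyl ethers are too hindered to react, giving the C6 aldehyde, which is used at once because C7 is epimerisable.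

Step 9
Reactants: 12 C6 aldehyde; 13 ethyl 2-[bis(2,2,2-trifluoroethoxy)phosphoryl]propanoate
Product: 14 Z-enoate vinyl lactone (ethyl ester at C4, Z C5=C6, vinyl at C8)
Conditions: 13, KN(SiMe3)2, 18-crown-6, THF, −78 °C; then 12, −78 °C
Reagents that add atoms: none
Why: The Still–Gennari variant of the Horner–Wadsworth–Emmons reaction (electron-poor phosphonate, dissociated potassium counter-ion, low temperature) should give the Z trisubstituted C5=C6 enoate under kinetic control and brings in C4, C5 and methyl C16.

Step 10
Reactants: 14 Z-enoate vinyl lactone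
Product: 15 C9 aldehyde (lactone with Z-enoate and formyl group on C8)
Conditions: O3, CH2Cl2–MeOH, −78 °C, Sudan red 7B end point; then Me2S, −78 °C to rt
Reagents that add atoms: ozone [O-][O+]=O
Why: Electrophilic ozone should cleave the isolated vinyl group much faster than the electron-poor trisubstituted enoate when dosed to a dye end point (selective ozonolysis), unveiling the C9 aldehyde, which cannot epimerise because C8 is fully substituted.

**Iodoenyne C10–C13**

Step 11
Reactants: 16 1,4-bis(trimethylsilyl)buta-1,3-diyne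
Product: 17 (trimethylsilyl)buta-1,3-diyne
Conditions: MeLi·LiBr (1 equiv), Et2O, rt; aq. NH4Cl; used as a solution
Reagents that add atoms: none
Why: One equivalent of methyllithium cleaves a single C–Si bond of the symmetrical diyne and the resulting lithium acetylide resists a second attack, a standard mono-desilylation.

Step 12
Reactants: 17 (trimethylsilyl)buta-1,3-diyne
Product: 19 (E)-(4-iodo-3-methylbut-3-en-1-yn-1-yl)trimethylsilane, via alkenylalane 18 (not isolated)
Conditions: Me3Al, (C5H5)2ZrCl2 (25 mol %), CH2Cl2, 0 °C to rt; then I2, THF, −30 to 0 °C; aq. K2CO3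
Reagents that add atoms: trimethylaluminium C[Al](C)C; iodine II
Why: Zirconium-catalysed methylalumination (Negishi carboalumination) adds methyl and aluminium syn across the terminal alkyne with aluminium at the terminus, and iodinolysis with retention gives the E iodide carrying methyl C20.

**Coupling and elaboration to the C4–C13 enal**

Step 13
Reactants: 15 C9 aldehyde; 19 (E)-(4-iodo-3-methylbut-3-en-1-yn-1-yl)trimethylsilane
Product: 20 C4–C13 allylic alcohol (both C9 epimers)
Conditions: CrCl2 (6 equiv), NiCl2 (2 mol %), degassed DMSO–THF 3:1, rt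
Reagents that add atoms: none
Why: The Nozaki–Hiyama–Kishi coupling forms C9–C10 by chemoselective addition of an alkenylchromium species to the hindered aldehyde in the presence of ester, lactone and silylalkyne with retention of the E geometry, and the C9 configuration is not relied on because steps 14 and 15 reset it.

Step 14
Reactants: 20 C4–C13 allylic alcohol (both C9 epimers)
Product: 21 C9 enynone
Conditions: Dess–Martin periodinane, NaHCO3, CH2Cl2, 0 °C to rt
Reagents that add atoms: none
Why: Dess–Martin oxidation converges both C9 epimers on one conjugated ketone.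

Step 15
Reactants: 21 C9 enynone
Product: 22 (9R) allylic alcohol
Conditions: (S)-tetrahydro-1-methyl-3,3-diphenyl-1H,3H-pyrrolo[1,2-c][1,3,2]oxazaborole (0.5 equiv), catecholborane, toluene, −78 °C; MeOH; aq. NaHCO3
Reagents that add atoms: none
Why: Corey–Bakshi–Shibata reduction with the (S)-oxazaborolidine should deliver hydride to the ketone face that gives the (9R) alcohol when the fully substituted C8 acts as the large group and the alkenyl group as the small one, and catecholborane at low temperature leaves lactone, enoate and alkyne untouched.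

Step 16
Reactants: 22 (9R) allylic alcohol
Product: 23 9-O-tert-butyldimethylsilyl ether of 22
Conditions: t-BuMe2SiOTf, 2,6-lutidine, CH2Cl2, −78 to 0 °C
Reagents that add atoms: tert-butyldimethylsilyl trifluoromethanesulfonate CC(C)(C)[Si](C)(C)OS(=O)(=O)C(F)(F)F
Why: The silyl triflate silylates the hindered C9 hydroxyl next to quaternary C8, and the robust ether will survive until the global deprotection.

Step 17
Reactants: 23 9-O-tert-butyldimethylsilyl ether
Product: 24 terminal alkyne (ethyl Z-enoate retained)
Conditions: K2CO3 (0.5 equiv), EtOH–THF, 0 °C to rt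
Reagents that add atoms: none
Why: Ethoxide-mediated protodesilylation removes only the alkynyl trimethylsilyl group, ethanol makes any ester exchange degenerate, and the hindered O-silyl ethers are stable to these conditions.

Step 18
Reactants: 24 terminal alkyne ester
Product: 25 Z allylic alcohol (C4 hydroxymethyl)
Conditions: i-Bu2AlH (2.2 equiv), CH2Cl2, −78 °C; aq. potassium sodium tartrate
Reagents that add atoms: none
Why: Diisobutylaluminium hydride at −78 °C should reduce the ethyl enoate to the allylic alcohol faster than the lactone, whose carbonyl is flanked by two fully substituted silyloxy carbons, and any lactol from partial over-reduction is returned to the lactone by the oxidant of step 19.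

Step 19
Reactants: 25 Z allylic alcohol
Product: 26 Z enal C4–C13 with terminal alkyne
Conditions: Dess–Martin periodinane, NaHCO3, CH2Cl2, 0 °C
Reagents that add atoms: none
Why: Buffered Dess–Martin oxidation gives the Z enal without touching the alkyne or the silyl ethers and would also re-oxidise any lactol to the lactone.

**Iodo enone C14–C1–C2–C3**

Step 20
Reactants: 27 propargyl alcohol
Product: 29 (Z)-3-iodo-2-methylprop-2-en-1-ol, via alkenylmagnesium alkoxide 28 (not isolated)
Conditions: MeMgBr (2.3 equiv), CuI (10 mol %), THF, −20 °C to rt; then I2, THF, −20 °C; aq. NH4Cl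
Reagents that add atoms: methylmagnesium bromide C[Mg]Br; iodine II
Why: Copper-catalysed anti carbomagnesiation of the propargylic alkoxide places methyl C15 on the internal carbon and magnesium cis to oxygen in a five-membered chelate, so iodinolysis with retention gives the Z iodide with iodine cis to the hydroxymethyl group.

Step 21
Reactants: 29 (Z)-3-iodo-2-methylprop-2-en-1-ol
Product: 30 (Z)-3-iodo-2-methylprop-2-enal
Conditions: MnO2 (excess), CH2Cl2, rt, dark; filtered solution used directly
Reagents that add atoms: none
Why: Manganese dioxide oxidises the allylic alcohol selectively under neutral conditions that preserve the Z vinyl iodide.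

Step 22
Reactants: 30 (Z)-3-iodo-2-methylprop-2-enal
Product: 32 (Z)-4-iodo-3-methylbut-3-ene-1,2-diol (racemic at C2), via hydroxy silane 31 (not isolated)
Conditions: i-PrOMe2SiCH2MgCl (from i-PrOMe2SiCH2Cl and Mg), THF, −20 to 0 °C; aq. NH4Cl; then 30% H2O2, KF, KHCO3, THF–MeOH, rt
Reagents that add atoms: [(isopropoxydimethylsilyl)methyl]magnesium chloride CC(C)O[Si](C)(C)C[Mg]Cl; hydrogen peroxide OO
Why: The silylmethyl Grignard reagent is a hydroxymethyl anion equivalent that adds to the aldehyde without touching the vinyl iodide, and Tamao oxidation of the C–Si bond unveils the C3 hydroxyl, while the racemic C2 carbinol is removed in step 24.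

Step 23
Reactants: 32 (Z)-4-iodo-3-methylbut-3-ene-1,2-diol
Product: 33 (Z)-1-(tert-butyldimethylsilyloxy)-4-iodo-3-methylbut-3-en-2-ol (racemic)
Conditions: t-BuMe2SiCl (1.05 equiv), imidazole, CH2Cl2, −20 to 0 °C
Reagents that add atoms: tert-butylchlorodimethylsilane CC(C)(C)[Si](C)(C)Cl
Why: The bulky silyl chloride silylates the primary hydroxyl in preference to the secondary allylic one, a standard selective protection.

Step 24
Reactants: 33 (Z)-1-(tert-butyldimethylsilyloxy)-4-iodo-3-methylbut-3-en-2-ol
Product: 34 (Z)-1-(tert-butyldimethylsilyloxy)-4-iodo-3-methylbut-3-en-2-one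
Conditions: Dess–Martin periodinane, NaHCO3, CH2Cl2, 0 °C
Reagents that add atoms: none
Why: Dess–Martin oxidation of the allylic carbinol gives the Z β-iodo enone under buffered conditions that do not isomerise the alkene.

**Assembly, macrocycle and key step**

Step 25
Reactants: 34 (Z)-1-(tert-butyldimethylsilyloxy)-4-iodo-3-methylbut-3-en-2-one; 26 Z enal C4–C13
Product: 36 open-chain aldol with all twenty skeletal carbons (3-O-silyl and free 4-hydroxyl), via boron enolate 35 (not isolated)
Conditions: (+)-diisopinocampheylboron triflate, Ipc2BOTf [from (−)-α-pinene], i-Pr2NEt, CH2Cl2, −78 °C; then 26, −78 to −20 °C; pH 7 buffer, MeOH, 30% H2O2, 0 °C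
Reagents that add atoms: none
Why: Enolisation of the α-silyloxy ketone with the dialkylboron triflate and a hindered amine should give the Z enolate, whose chair (Zimmerman–Traxler) transition state gives the 3,4-syn boron aldol and forms C3–C4, while the isopinocampheyl ligands direct attack to the Re face of the aldehyde and so set the absolute configuration at C3 and C4.

Step 26
Reactants: 36 open-chain aldol
Product: 37 4-O-triethylsilyl ether of 36
Conditions: Et3SiOTf, 2,6-lutidine, CH2Cl2, −78 °C
Reagents that add atoms: triethylsilyl trifluoromethanesulfonate CC[Si](CC)(CC)OS(=O)(=O)C(F)(F)F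
Why: Silylation of the C4 hydroxyl blocks retro-aldol and dehydration during the amine-mediated coupling and the heating to come, and a secondary triethylsilyl ether can later be removed in the presence of the tertiary ones.

Step 27
Reactants: 37 4-O-triethylsilyl ether (Z iodo enone and terminal alkyne)
Product: 38 14-membered dienynone
Conditions: Pd(PPh3)4 (20 mol %), CuI (40 mol %), i-Pr2NEt, degassed THF, 1 mM, syringe-pump addition, rt
Reagents that add atoms: none
Why: Intramolecular Sonogashira coupling forms C13–C14 and the 14-membered ring, since oxidative addition of zerovalent palladium to the activated β-iodo enone is fast, the copper acetylide transmetallates, and high dilution with slow addition favours ring closure over oligomerisation, with retention of the C14=C1 geometry.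

Step 28
Reactants: 38 14-membered dienynone
Product: 39 14-membered trienone (C10=C11 E, C12=C13 Z, C14=C1 with C2 cis to C13)
Conditions: H2 (1 atm), Pd/CaCO3 poisoned with Pb(OAc)2, quinoline, EtOAc–hexane, 0 °C, uptake monitored; filtered cold
Reagents that add atoms: none
Why: Lindlar semihydrogenation adds hydrogen syn to the alkyne only and so gives the Z C12=C13 alkene that completes the triene, and the product is handled cold because it may begin to cyclise.

Step 29
Reactants: 39 14-membered trienone
Product: 40 trans-fused bicyclo[8.4.0] dienone (complete briarane skeleton)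
Conditions: degassed toluene (5 mM), 2,6-di-tert-butyl-4-methylphenol, 110 °C, dark
Reagents that add atoms: none
Why: Proposed new method: on heating, the triene C10=C11–C12=C13–C14=C1 should adopt its helical s-cis,s-cis form and close by a thermal six-electron disrotatory electrocyclisation in which C1 bonds to C10 across the 14-membered ring; the closest known reaction type is the thermal 6π closure of open-chain Z-hexatrienes released by alkyne semihydrogenation, including the previtamin D to pyrocalciferol closure that also creates a methyl-bearing quaternary carbon. The six-membered ring (C1, C10–C14) closes in this pericyclic mode, whereas the ten-membered ring (C1–C10) needs no bond of its own because it is what remains of the 14-membered perimeter once the transannular bond exists. The relative configuration at C1 and C10 follows from disrotation of a triene whose outward groups are C9 and methyl C15 and whose inward groups are H10 and the C2 carbonyl, so C9 and C15 end up cis, H10 and C15 trans, and the ring fusion trans; the absolute sense at both centres is relayed from C9. The selectivity required is torquoselectivity (one helical sense): allylic 1,3-strain between methyl C20 and C9 should hold H9 in the triene plane, so that C8 and the tether, stiffened by the Z C5=C6 alkene and the lactone, lie on the face of C10 at which C1 arrives, which corresponds to the configuration of the target. The inward group on C1 is a carbonyl carbon without hydrogen, so the 1,7-hydrogen shift typical of Z-trienes is shut off, and the reversible oxa-6π closure of the Z-dienone to a 2H-pyran only stores material that should drain into the more stable carbocycle.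

**End game**

Step 30
Reactants: 40 trans-fused bicyclic dienone
Product: 41 C4 alcohol (β-hydroxy ketone)
Conditions: pyridinium p-toluenesulfonate (cat.), MeOH–CH2Cl2, 0 °C
Reagents that add atoms: none
Why: Mild acid methanolysis should cleave the secondary allylic triethylsilyl ether at C4 much faster than the two tertiary triethylsilyl ethers and the secondary tert-butyldimethylsilyl ethers, freeing the hydroxyl that directs step 31.

Step 31
Reactants: 41 C4 alcohol
Product: 43 2,4-syn diol, via boron chelate 42 (not isolated)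
Conditions: Et2BOMe, THF–MeOH 4:1, −78 °C; then NaBH4, −78 °C; AcOH; MeOH co-evaporation
Reagents that add atoms: none
Why: In the Narasaka–Prasad reduction the diethylboron chelate between the C4 oxygen and the C2 ketone is reduced by external axial hydride delivery, which should give the 2,4-syn (and 2,3-syn) diol and hence the C2 configuration of the target, while the lactone is inert to borohydride at −78 °C.

Step 32
Reactants: 43 2,4-syn diol
Product: 44 hexaol (hydroxyls at C2, C3, C4, C8, C9, C17)
Conditions: HF·pyridine, pyridine, THF, 0 °C to rt (polypropylene vessel)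
Reagents that add atoms: none
Why: Buffered hydrogen fluoride–pyridine removes all four remaining silyl ethers (global desilylation) without acid strong enough to disturb the diene or the lactone.

Step 33
Reactants: 44 hexaol
Product: 45 2,3,4,9-tetraacetate (diene intact, C8 and C17 hydroxyls free)
Conditions: Ac2O, pyridine, 4-(dimethylamino)pyridine (cat.), CH2Cl2, 0 °C to rt
Reagents that add atoms: acetic anhydride CC(=O)OC(C)=O
Why: Acetylation with nucleophilic catalysis esterifies the four secondary alcohols, while the tertiary C8 and C17 hydroxyls are too hindered to react under these conditions.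

Step 34
Reactants: 45 2,3,4,9-tetraacetate
Product: 46 CNP0203328.1 (target)
Conditions: OsO4 (1.05 equiv), pyridine, THF, −78 to −30 °C; aq. NaHSO3
Reagents that add atoms: osmium tetroxide O=[Os](=O)(=O)=O
Why: Stoichiometric osmium tetroxide syn-dihydroxylation should take place at the more electron-rich trisubstituted C11=C12 bond of the diene rather than at C13=C14 (shielded by quaternary C1) or C5=C6 (deactivated by two allylic acyloxy groups), from the face carrying H10 and away from C9 and methyl C15, which sets C11 and C12 and leaves the new diol free.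

**Compound list**

1 | methyl (S)-2,2-dimethyl-1,3-dioxolane-4-carboxylate | COC(=O)[C@@H]1COC(C)(C)O1 | starting material
2 | ethyl 2-(triphenylphosphoranylidene)propanoate | CCOC(=O)C(C)=P(c1ccccc1)(c1ccccc1)c1ccccc1 | starting material
3 | (S)-2,2-dimethyl-1,3-dioxolane-4-carbaldehyde | O=C[C@@H]1COC(C)(C)O1 | intermediate
4 | ethyl (E)-3-[(R)-2,2-dimethyl-1,3-dioxolan-4-yl]-2-methylprop-2-enoate | CCOC(=O)/C(C)=C/[C@@H]1COC(C)(C)O1 | intermediate
5 | ethyl (2E,4R)-4,5-dihydroxy-2-methylpent-2-enoate | CCOC(=O)/C(C)=C/[C@@H](O)CO | intermediate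
6 | (R)-5-(hydroxymethyl)-3-methylfuran-2(5H)-one | OC[C@@H]1OC(=O)C(C)=C1 | intermediate
7 | (R)-3-methyl-5-[(triethylsilyloxy)methyl]furan-2(5H)-one | CC[Si](CC)(CC)OC[C@@H]1OC(=O)C(C)=C1 | intermediate
8 | 2-C-methyl-5-O-triethylsilyl-L-ribono-1,4-lactone | CC[Si](CC)(CC)OC[C@@H]1OC(=O)[C@@](C)(O)[C@H]1O | intermediate
9 | C8 keto lactone, (3S,5S)-3-hydroxy-3-methyl-5-[(triethylsilyloxy)methyl]oxolane-2,4-dione | CC[Si](CC)(CC)OC[C@@H]1OC(=O)[C@@](C)(O)C1=O | intermediate
10 | C8 vinyl carbinol, (3S,4R,5S)-4-ethenyl-3,4-dihydroxy-3-methyl-5-[(triethylsilyloxy)methyl]oxolan-2-one | CC[Si](CC)(CC)OC[C@@H]1OC(=O)[C@@](C)(O)[C@@]1(O)C=C | intermediate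
11 | tris-silylated vinyl lactone (8,17-bis-O-triethylsilyl ether of 10) | CC[Si](CC)(CC)OC[C@@H]1OC(=O)[C@@](C)(O[Si](CC)(CC)CC)[C@@]1(O[Si](CC)(CC)CC)C=C | intermediate
12 | C6 aldehyde of the bis-silylated vinyl lactone | O=C[C@@H]1OC(=O)[C@@](C)(O[Si](CC)(CC)CC)[C@@]1(O[Si](CC)(CC)CC)C=C | intermediate
13 | ethyl 2-[bis(2,2,2-trifluoroethoxy)phosphoryl]propanoate | CCOC(=O)C(C)P(=O)(OCC(F)(F)F)OCC(F)(F)F | starting material
14 | Z-enoate vinyl lactone | CCOC(=O)/C(C)=C\[C@@H]1OC(=O)[C@@](C)(O[Si](CC)(CC)CC)[C@@]1(O[Si](CC)(CC)CC)C=C | intermediate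
15 | C9 aldehyde, lactone fragment C4–C9 | CCOC(=O)/C(C)=C\[C@@H]1OC(=O)[C@@](C)(O[Si](CC)(CC)CC)[C@@]1(O[Si](CC)(CC)CC)C=O | intermediate
16 | 1,4-bis(trimethylsilyl)buta-1,3-diyne | C[Si](C)(C)C#CC#C[Si](C)(C)C | starting material
17 | (trimethylsilyl)buta-1,3-diyne | C#CC#C[Si](C)(C)C | intermediate
18 | (E)-dimethyl[2-methyl-4-(trimethylsilyl)but-1-en-3-yn-1-yl]alane | C[Al](C)/C=C(C)/C#C[Si](C)(C)C | intermediate
19 | (E)-(4-iodo-3-methylbut-3-en-1-yn-1-yl)trimethylsilane | I/C=C(C)/C#C[Si](C)(C)C | intermediate
20 | C4–C13 allylic alcohol, both C9 epimers | CCOC(=O)/C(C)=C\[C@@H]1OC(=O)[C@@](C)(O[Si](CC)(CC)CC)[C@@]1(O[Si](CC)(CC)CC)C(O)/C=C(C)/C#C[Si](C)(C)C | intermediate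
21 | C9 enynone | CCOC(=O)/C(C)=C\[C@@H]1OC(=O)[C@@](C)(O[Si](CC)(CC)CC)[C@@]1(O[Si](CC)(CC)CC)C(=O)/C=C(C)/C#C[Si](C)(C)C | intermediate
22 | (9R) allylic alcohol C4–C13 | CCOC(=O)/C(C)=C\[C@@H]1OC(=O)[C@@](C)(O[Si](CC)(CC)CC)[C@@]1(O[Si](CC)(CC)CC)[C@H](O)/C=C(C)/C#C[Si](C)(C)C | intermediate
23 | 9-O-tert-butyldimethylsilyl ether of 22 | CCOC(=O)/C(C)=C\[C@@H]1OC(=O)[C@@](C)(O[Si](CC)(CC)CC)[C@@]1(O[Si](CC)(CC)CC)[C@H](O[Si](C)(C)C(C)(C)C)/C=C(C)/C#C[Si](C)(C)C | intermediate
24 | terminal alkyne with ethyl Z-enoate | CCOC(=O)/C(C)=C\[C@@H]1OC(=O)[C@@](C)(O[Si](CC)(CC)CC)[C@@]1(O[Si](CC)(CC)CC)[C@H](O[Si](C)(C)C(C)(C)C)/C=C(C)/C#C | intermediate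
25 | Z allylic alcohol with terminal alkyne | OC/C(C)=C\[C@@H]1OC(=O)[C@@](C)(O[Si](CC)(CC)CC)[C@@]1(O[Si](CC)(CC)CC)[C@H](O[Si](C)(C)C(C)(C)C)/C=C(C)/C#C | intermediate
26 | Z enal C4–C13 with terminal alkyne | O=C/C(C)=C\[C@@H]1OC(=O)[C@@](C)(O[Si](CC)(CC)CC)[C@@]1(O[Si](CC)(CC)CC)[C@H](O[Si](C)(C)C(C)(C)C)/C=C(C)/C#C | intermediate
27 | propargyl alcohol | C#CCO | starting material
28 | (Z)-alkenylmagnesium bromide alkoxide from carbomagnesiation | Br[Mg]/C=C(C)\CO[Mg]Br | intermediate
29 | (Z)-3-iodo-2-methylprop-2-en-1-ol | I/C=C(C)\CO | intermediate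
30 | (Z)-3-iodo-2-methylprop-2-enal | I/C=C(C)\C=O | intermediate
31 | (Z)-4-iodo-1-(isopropoxydimethylsilyl)-3-methylbut-3-en-2-ol (racemic) | I/C=C(C)\C(O)C[Si](C)(C)OC(C)C | intermediate
32 | (Z)-4-iodo-3-methylbut-3-ene-1,2-diol (racemic) | I/C=C(C)\C(O)CO | intermediate
33 | (Z)-1-(tert-butyldimethylsilyloxy)-4-iodo-3-methylbut-3-en-2-ol (racemic) | I/C=C(C)\C(O)CO[Si](C)(C)C(C)(C)C | intermediate
34 | (Z)-1-(tert-butyldimethylsilyloxy)-4-iodo-3-methylbut-3-en-2-one | I/C=C(C)\C(=O)CO[Si](C)(C)C(C)(C)C | intermediate
35 | Z(O) diisopinocampheylboron enolate of 34 | I/C=C(C)\C(OB([C@H]1C[C@H]2C[C@@H]([C@@H]1C)C2(C)C)[C@H]1C[C@H]2C[C@@H]([C@@H]1C)C2(C)C)=C\O[Si](C)(C)C(C)(C)C | intermediate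
36 | open-chain syn aldol, all twenty skeletal carbons | I/C=C(C)\C(=O)[C@H](O[Si](C)(C)C(C)(C)C)[C@@H](O)/C(C)=C\[C@@H]1OC(=O)[C@@](C)(O[Si](CC)(CC)CC)[C@@]1(O[Si](CC)(CC)CC)[C@H](O[Si](C)(C)C(C)(C)C)/C=C(C)/C#C | intermediate
37 | 4-O-triethylsilyl ether of 36 | I/C=C(C)\C(=O)[C@H](O[Si](C)(C)C(C)(C)C)[C@@H](O[Si](CC)(CC)CC)/C(C)=C\[C@@H]1OC(=O)[C@@](C)(O[Si](CC)(CC)CC)[C@@]1(O[Si](CC)(CC)CC)[C@H](O[Si](C)(C)C(C)(C)C)/C=C(C)/C#C | intermediate
38 | 14-membered dienynone | CC(C)(C)[Si](C)(C)O[C@@H]1[C@@H](O[Si](CC)(CC)CC)/C(C)=C\[C@@H]2OC(=O)[C@@](C)(O[Si](CC)(CC)CC)[C@@]2(O[Si](CC)(CC)CC)[C@H](O[Si](C)(C)C(C)(C)C)/C=C(C)/C#C/C=C(C)\C1=O | intermediate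
39 | 14-membered trienone | CC(C)(C)[Si](C)(C)O[C@@H]1[C@@H](O[Si](CC)(CC)CC)/C(C)=C\[C@@H]2OC(=O)[C@@](C)(O[Si](CC)(CC)CC)[C@@]2(O[Si](CC)(CC)CC)[C@H](O[Si](C)(C)C(C)(C)C)/C=C(C)/C=C\C=C(C)/C1=O | intermediate
40 | trans-fused bicyclo[8.4.0] dienone | CC(C)(C)[Si](C)(C)O[C@@H]1[C@@H](O[Si](CC)(CC)CC)/C(C)=C\[C@@H]2OC(=O)[C@@](C)(O[Si](CC)(CC)CC)[C@@]2(O[Si](CC)(CC)CC)[C@H](O[Si](C)(C)C(C)(C)C)[C@H]2C(C)=CC=C[C@]2(C)C1=O | intermediate
41 | C4 alcohol of the bicyclic dienone | CC(C)(C)[Si](C)(C)O[C@@H]1[C@@H](O)/C(C)=C\[C@@H]2OC(=O)[C@@](C)(O[Si](CC)(CC)CC)[C@@]2(O[Si](CC)(CC)CC)[C@H](O[Si](C)(C)C(C)(C)C)[C@H]2C(C)=CC=C[C@]2(C)C1=O | intermediate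
42 | 4-O-diethylboryl chelate of 41 | CC(C)(C)[Si](C)(C)O[C@@H]1[C@@H](OB(CC)CC)/C(C)=C\[C@@H]2OC(=O)[C@@](C)(O[Si](CC)(CC)CC)[C@@]2(O[Si](CC)(CC)CC)[C@H](O[Si](C)(C)C(C)(C)C)[C@H]2C(C)=CC=C[C@]2(C)C1=O | intermediate
43 | 2,4-syn diol | CC(C)(C)[Si](C)(C)O[C@@H]1[C@@H](O)/C(C)=C\[C@@H]2OC(=O)[C@@](C)(O[Si](CC)(CC)CC)[C@@]2(O[Si](CC)(CC)CC)[C@H](O[Si](C)(C)C(C)(C)C)[C@H]2C(C)=CC=C[C@]2(C)[C@H]1O | intermediate
44 | hexaol diene | O[C@@H]1[C@@H](O)/C(C)=C\[C@@H]2OC(=O)[C@@](C)(O)[C@@]2(O)[C@H](O)[C@H]2C(C)=CC=C[C@]2(C)[C@H]1O | intermediate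
45 | 2,3,4,9-tetraacetate diene | CC(=O)O[C@@H]1[C@@H](OC(C)=O)/C(C)=C\[C@@H]2OC(=O)[C@@](C)(O)[C@@]2(O)[C@H](OC(C)=O)[C@H]2C(C)=CC=C[C@]2(C)[C@H]1OC(C)=O | intermediate
46 | CNP0203328.1 | CC(=O)O[C@@H]1[C@@H](OC(C)=O)/C(C)=C\[C@@H]2OC(=O)[C@@](C)(O)[C@@]2(O)[C@H](OC(C)=O)[C@H]2[C@](C)(O)[C@H](O)C=C[C@]2(C)[C@H]1OC(C)=O | target

**Step count**

Total: 34 steps. Longest linear sequence: 27 steps (steps 1–10, 13–19 and 25–34, from compound 1).

**Steps most likely to fail**

1. Step 29 (transannular electrocyclisation). The closure may stall because of the inward carbonyl group and ring strain, or the triene may coil in the wrong helical sense (poor torquoselectivity), or the product may suffer 1,5-hydrogen shift on prolonged heating. Fallback with known chemistry: close the six-membered ring in the open chain, where thermal 6π closure of semihydrogenated dienynes is established, and close the ten-membered ring afterwards by an aldol. The fallback sets out from enal 26 and iodo enone 34. An intermolecular Sonogashira coupling [Pd(PPh3)4, CuI, i-Pr2NEt, THF] would give the open-chain dienynone enal F1. Semihydrogenation over Pd/CaCO3 poisoned with Pb(OAc)2 would give the open-chain trienone enal F2. Heating in toluene would give the cyclohexadienyl ketone enal F3, with C9 and methyl C15 cis; the two helical senses, now controlled only by allylic strain at C9, would be separated by chromatography. An intramolecular boron aldol of F3 at high dilution (Ipc2BOTf, i-Pr2NEt), a known ring-closing reaction type though demanding at this ring size, would form C3–C4 and the ten-membered ring. It returns to the route at C4 alcohol 41.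

2. Step 27 (macrocyclic Sonogashira coupling). Ring closure may lose to oligomerisation or to oxidative homocoupling of the alkyne, and the β-iodo enone may isomerise before it couples. Fallback: reverse the order of the two couplings. The same intermolecular Sonogashira coupling of 26 and 34 gives the open-chain dienynone enal F1. An intramolecular boron aldol (Ipc2BOTf, i-Pr2NEt, CH2Cl2, high dilution) then closes the 14-membered ring at C3–C4 and gives the 14-membered C4-hydroxy dienynone F4. Silylation with Et3SiOTf and 2,6-lutidine returns to the route at 38.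

3. Step 2 (photochemical isomerisation and lactonisation). Isomerisation may stop at a photostationary mixture or be diverted into photodeconjugation or butenolide photodimerisation. Fallback: set the Z geometry by olefination. Crude aldehyde 3 (from 1 with i-Bu2AlH) is treated with the potassium salt of phosphonate 13 [KN(SiMe3)2, 18-crown-6, THF, −78 °C; Still–Gennari] to give ethyl (Z)-3-[(R)-2,2-dimethyl-1,3-dioxolan-4-yl]-2-methylprop-2-enoate F5. In CF3CO2H–H2O this loses the acetonide and lactonises spontaneously, rejoining the route at butenolide 6.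

**Further compounds**

F1 | step 29 | open-chain dienynone enal | O=C/C(C)=C\[C@@H]1OC(=O)[C@@](C)(O[Si](CC)(CC)CC)[C@@]1(O[Si](CC)(CC)CC)[C@H](O[Si](C)(C)C(C)(C)C)/C=C(C)/C#C/C=C(C)\C(=O)CO[Si](C)(C)C(C)(C)C
F2 | step 29 | open-chain trienone enal | O=C/C(C)=C\[C@@H]1OC(=O)[C@@](C)(O[Si](CC)(CC)CC)[C@@]1(O[Si](CC)(CC)CC)[C@H](O[Si](C)(C)C(C)(C)C)/C=C(C)/C=C\C=C(C)/C(=O)CO[Si](C)(C)C(C)(C)C
F3 | step 29 | cyclohexadienyl ketone enal | O=C/C(C)=C\[C@@H]1OC(=O)[C@@](C)(O[Si](CC)(CC)CC)[C@@]1(O[Si](CC)(CC)CC)[C@H](O[Si](C)(C)C(C)(C)C)[C@H]1C(C)=CC=C[C@]1(C)C(=O)CO[Si](C)(C)C(C)(C)C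
F4 | step 27 | 14-membered C4-hydroxy dienynone | CC(C)(C)[Si](C)(C)O[C@@H]1[C@@H](O)/C(C)=C\[C@@H]2OC(=O)[C@@](C)(O[Si](CC)(CC)CC)[C@@]2(O[Si](CC)(CC)CC)[C@H](O[Si](C)(C)C(C)(C)C)/C=C(C)/C#C/C=C(C)\C1=O
F5 | step 2 | ethyl (Z)-3-[(R)-2,2-dimethyl-1,3-dioxolan-4-yl]-2-methylprop-2-enoate | CCOC(=O)/C(C)=C\[C@@H]1COC(C)(C)O1
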